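The α-methylene-γ-butyrolactone (ring O–C6–C7–C11–C12, exocyclic C13) is disconnected to an aldehyde, a terminal allene and CO2. One nickel-mediated three-component coupling bonds the central allene carbon C11 to CO2 (C12) and the substituted allene terminus C7 to the aldehyde carbon C6. This joins the two halves, builds the lactone, leaves C11=C13, and sets C6 and C7 under control of C8. The precursors are a (Z)-enal bearing the cis-2,3-epoxide and a vinyl group (C1–C6, C15), and a silyloxy allene bearing an isopropenyl group (C7–C11, C13, C14). Both arms end cis on the lactone, so metathesis closes C1=C10 and peripheral epoxidation completes the core.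

Key step: step 12

Remark: atoms carry germacrane numbers (ring C1–C10, lactone C11–C13, methyl C14, CH2OH C15). The facial sense of the allylboranes made from (+)-Ipc2BOMe is taken from the usual chair model, and the antipodal borane would be used if it proved opposite.

Step 1
Reactants: 1 but-2-yne-1,4-diol
Product: 2 4-(tert-butyldiphenylsilyloxy)but-2-yn-1-ol
Conditions: TBDPSCl (0.3 equiv), imidazole, DMF, 0 °C to rt
Reagents that add atoms: tert-butylchlorodiphenylsilane CC(C)(C)[Si](Cl)(c1ccccc1)c1ccccc1
Why: Statistical monosilylation of the symmetrical diol used in excess should give the mono ether whose protected oxygen becomes the C15 hydroxyl (silyl ether formation).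

Step 2
Reactants: 2 4-(tert-butyldiphenylsilyloxy)but-2-yn-1-ol
Product: 4 (Z)-4-(tert-butyldiphenylsilyloxy)-3-iodobut-2-en-1-ol, via cyclic vinylalanate 3 (not isolated)
Conditions: NaAlH2(OCH2CH2OMe)2, THF, 0 °C to rt; I2, −78 °C to 0 °C
Reagents that add atoms: iodine II
Why: The free hydroxyl directs a trans-hydroalumination that places aluminium on the distal alkyne carbon (C4) in a five-membered alanate, and iodinolysis with retention should leave iodine cis to C6, which fixes the later C4=C5 geometry.

Step 3
Reactants: 4 (Z)-4-(tert-butyldiphenylsilyloxy)-3-iodobut-2-en-1-ol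
Product: 5 (Z)-vinyl iodide bis-silyl ether (C6–OSiEt3 and C15–OTBDPS)
Conditions: Et3SiCl, imidazole, CH2Cl2, 0 °C
Reagents that add atoms: chlorotriethylsilane CC[Si](Cl)(CC)CC
Why: Silyl ether formation masks the C6 hydroxyl with a group that can later be oxidised off selectively, and it prevents butenolide formation in the carbonylation.

Step 4
Reactants: 5 (Z)-vinyl iodide bis-silyl ether
Product: 6 (Z)-2-(tert-butyldiphenylsilyloxymethyl)-4-(triethylsilyloxy)but-2-enal
Conditions: Pd(PPh3)4 (cat.), CO (3 atm), n-Bu3SnH (slow addition), THF, 50 °C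
Reagents that add atoms: carbon monoxide [C-]#[O+]
Why: Oxidative addition of zerovalent palladium, CO insertion and hydride transfer from tin (palladium-catalysed reductive carbonylation) should replace iodine by CHO (C3) with retention, and this avoids a vinyl carbanion that would suffer migration of the cis silyl group.

Step 5
Reactants: 6 (Z)-2-(tert-butyldiphenylsilyloxymethyl)-4-(triethylsilyloxy)but-2-enal
Product: 7 (2S,3S)-syn-chlorohydrin (C3–OH, C2–Cl, C1 vinyl, (Z)-C4=C5)
Conditions: allyl chloride, (+)-Ipc2BOMe, LiN(c-C6H11)2, Et2O, −95 °C; BF3·OEt2; then 6, −95 °C; NaOAc, H2O2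
Reagents that add atoms: allyl chloride C=CCCl
Why: Brown-type allylboration with the (Z)-γ-chloroallylborane runs through a chair transition state, so the (Z)-geometry should give the syn chlorohydrin and the isopinocampheyl groups should direct attack to the Re face, which sets C3 and C2.

Step 6
Reactants: 7 (2S,3S)-syn-chlorohydrin
Product: 8 cis-2,3-epoxide (2R,3S) bearing the C1 vinyl group and the C6–OSiEt3 ether
Conditions: DBU, CH2Cl2, rt
Reagents that add atoms: none
Why: In this Williamson-type closure O3 displaces the allylic chloride at C2 with inversion, so the syn chlorohydrin should give only the cis-epoxide.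

Step 7
Reactants: 8 cis-2,3-epoxide triethylsilyl ether
Product: 9 west enal: (Z)-enal C6HO–C5H=C4(CH2OTBDPS) carrying the (2R,3S)-cis-vinyl epoxide at C4
Conditions: (COCl)2, DMSO, CH2Cl2, −78 to −40 °C; Et3N
Reagents that add atoms: none
Why: Under Swern conditions the chlorosulfonium salt exchanges a primary triethylsilyl ether much faster than the tert-butyldiphenylsilyl ether, so the C6 ether should go directly to the (Z)-enal without acid, which would trigger furan formation.

Step 8
Reactants: 10 3-(trimethylsilyl)prop-2-ynal
Product: 11 (R)-5-methyl-1-(trimethylsilyl)hex-5-en-1-yn-3-ol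
Conditions: 2-methylallylmagnesium chloride, (+)-Ipc2BOMe, Et2O, −78 °C to rt; then 10, −78 °C; NaOH, H2O2, 0 °C
Reagents that add atoms: 2-methylallylmagnesium chloride C=C(C)C[Mg]Cl
Why: Brown methallylboration through a chair transition state should add to the Re face of the alkynal and set C8 with the configuration of the target.

Step 9
Reactants: 11 (R)-5-methyl-1-(trimethylsilyl)hex-5-en-1-yn-3-ol
Product: 12 (R)-5-methylhex-5-en-1-yn-3-ol
Conditions: K2CO3 (cat.), MeOH, rt
Reagents that add atoms: none
Why: Methanolysis of the alkynyl–silicon bond should free the terminal alkyne without touching C8.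

Step 10
Reactants: 12 (R)-5-methylhex-5-en-1-yn-3-ol
Product: 13 (R)-triethyl(5-methylhex-5-en-1-yn-3-yloxy)silane
Conditions: Et3SiCl, imidazole, CH2Cl2, 0 °C
Reagents that add atoms: chlorotriethylsilane CC[Si](Cl)(CC)CC
Why: Silyl ether formation blocks O8, so that O8 can neither bind nickel nor compete with O6 in the later lactonisation.

Step 11
Reactants: 13 (R)-triethyl(5-methylhex-5-en-1-yn-3-yloxy)silane
Product: 14 east allene: (R)-triethyl(6-methylhepta-1,2,6-trien-4-yloxy)silane
Conditions: (CH2O)n, CuBr, i-Pr2NH, 1,4-dioxane, reflux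
Reagents that add atoms: formaldehyde (as paraformaldehyde) C=O
Why: In the Crabbé homologation, aminomethylation of the copper acetylide followed by 1,5-hydride transfer and loss of imine should turn C≡C–H into C7H=C11=C13H2 and leave C8 untouched.

Step 12
Reactants: 14 east allene; 9 west enal
Product: 17 cis-4,5-disubstituted α-methylene-γ-butyrolactone carrying the west arm at C6 and the east arm at C7 (C6 C7 C8 as in the target), via nickelalactone 15 (not isolated), via hydroxy acid 16 (not isolated)
Conditions: Ni(cod)2 (1.2 equiv), DBU, CO2 (1 atm), THF, 0 °C, 14 (1.2 equiv); then 9, 0 °C to rt; aq citric acid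
Reagents that add atoms: carbon dioxide O=C=O
Why: Zerovalent nickel couples CO2 to the unsubstituted C11=C13 π bond of 14 on the face away from C8 (oxidative cyclisation), which forms C11–C12 and gives nickelalactone 15, a chelated 2-carboxyallyl complex of divalent nickel in which C8 is cis to C13. Aldehyde 9, added only after all zerovalent nickel is consumed, binds to nickel and is attacked by C7 through a six-membered chair (allyl transfer with allylic transposition), which forms C6–C7 and regenerates C11=C13; protonolysis gives 16. The closest known reaction type is the nickel-mediated sequential addition of CO2 and an aldehyde to a terminal allene, akin to the cyclisation–lactonisation of 2-carboalkoxy-π-allylnickel complexes. The only ring closed is the five-membered lactone, by 5-exo-trig attack of O6 on the carboxyl carbon C12 of 16 on acidification. The (Z)-allyl geometry with the alkenyl group of 9 equatorial gives the syn adduct and hence the cis C6/C7 relationship, while C8 fixes the face of C7: allylic 1,3-strain holds H8 in the allyl plane toward C13, C9 stands anti to the incoming aldehyde and the smaller silyloxy oxygen sits outside. The step needs 1,2- rather than 1,4-addition, secured by the β,β-disubstituted enal, attack by C7 rather than C13, secured by nickel resting on the unhindered C13, and survival of the vinyl epoxide and isopropenyl group, secured by the order of addition and by the poor ligand quality of a 1,1-disubstituted alkene.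

Step 13
Reactants: 17 lactone with C8–OSiEt3
Product: 18 lactone with free C8–OH
Conditions: HF·pyridine, excess pyridine, THF, 0 °C
Reagents that add atoms: none
Why: Fluoride should cleave the secondary triethylsilyl ether far faster than the tert-butyldiphenylsilyl ether, the pyridine buffer spares the vinyl epoxide, and migration of the lactone to O8 would need a strained bicyclic intermediate.

Step 14
Reactants: 18 lactone with free C8–OH
Product: 19 C8 angelate
Conditions: angelic acid, 2,4,6-trichlorobenzoyl chloride, Et3N, toluene, rt; then 18, 70 °C, no DMAP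
Reagents that add atoms: angelic acid C/C=C(/C)C(=O)O
Why: Yamaguchi esterification through the mixed anhydride acylates O8 with retention at C8, and leaving out nucleophilic catalysts should avoid addition–elimination isomerisation of the (Z)-angelate to the tiglate.

Step 15
Reactants: 19 C8 angelate
Product: 20 ten-membered (1(10)Z,4Z)-diene with the cis-2,3-epoxide (silyl ether at O15)
Conditions: second-generation Hoveyda–Grubbs catalyst (10 mol %), 1,4-benzoquinone, toluene (1 mM), 60 °C, argon purge
Reagents that add atoms: none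
Why: Ring-closing metathesis should start at the monosubstituted C1 vinyl group and close onto the isopropenyl group. The two arms are cis on the lactone, the cis-epoxide and (Z)-C4=C5 turn the west arm back, ring strain allows only the (Z)-C1=C10 alkene, and the electron-poor C11=C13 and the trisubstituted alkenes are slower partners.

Step 16
Reactants: 20 ten-membered diene
Product: 21 1,10;2,3-diepoxide (silyl ether of the target)
Conditions: mCPBA, NaHCO3, CH2Cl2, −20 to 0 °C
Reagents that add atoms: mCPBA OOC(=O)c1cccc(Cl)c1
Why: In this Prilezhaev epoxidation C1=C10 is the only electron-rich alkene, since C4=C5 carries three allylic C–O bonds and C11=C13 and the angelate are conjugated to carbonyls. Its two allylic ring bonds (C2–C3 and C9–C8) point to one side, so attack on the open peripheral face, anti to C3 with H2 in the alkene plane, should set C1 and C10 as in the target.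

Step 17
Reactants: 21 1,10;2,3-diepoxide silyl ether
Product: 22 target CNP0157626.1
Conditions: n-Bu4NF, AcOH (1:1), THF, 0 °C to rt
Reagents that add atoms: none
Why: Buffered fluoride should cleave the primary allylic silyl ether, and the near-neutral medium should spare the epoxides, the α-methylene lactone and the angelate.

Compound list
1 | but-2-yne-1,4-diol | OCC#CCO | starting material
2 | 4-(tert-butyldiphenylsilyloxy)but-2-yn-1-ol | OCC#CCO[Si](c1ccccc1)(c1ccccc1)C(C)(C)C | intermediate
3 | cyclic sodium vinylalanate (five-membered O–Al–C4 ring) | [Na+].COCCO[Al-]1(OCCOC)OCC=C1CO[Si](c1ccccc1)(c1ccccc1)C(C)(C)C | intermediate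
4 | (Z)-4-(tert-butyldiphenylsilyloxy)-3-iodobut-2-en-1-ol | OC/C=C(\I)CO[Si](c1ccccc1)(c1ccccc1)C(C)(C)C | intermediate
5 | (Z)-vinyl iodide bis-silyl ether | CC[Si](CC)(CC)OC/C=C(\I)CO[Si](c1ccccc1)(c1ccccc1)C(C)(C)C | intermediate
6 | (Z)-2-(tert-butyldiphenylsilyloxymethyl)-4-(triethylsilyloxy)but-2-enal | CC[Si](CC)(CC)OC/C=C(\C=O)CO[Si](c1ccccc1)(c1ccccc1)C(C)(C)C | intermediate
7 | (2S,3S)-syn-chlorohydrin, (Z)-C4=C5 | CC[Si](CC)(CC)OC/C=C(/CO[Si](c1ccccc1)(c1ccccc1)C(C)(C)C)[C@H](O)[C@@H](Cl)C=C | intermediate
8 | (2R,3S)-cis-vinyl epoxide, C6 triethylsilyl ether | CC[Si](CC)(CC)OC/C=C(/CO[Si](c1ccccc1)(c1ccccc1)C(C)(C)C)[C@@H]1O[C@@H]1C=C | intermediate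
9 | west enal, (Z)-enal with (2R,3S)-cis-vinyl epoxide | O=C/C=C(/CO[Si](c1ccccc1)(c1ccccc1)C(C)(C)C)[C@@H]1O[C@@H]1C=C | intermediate
10 | 3-(trimethylsilyl)prop-2-ynal | C[Si](C)(C)C#CC=O | starting material
11 | (R)-5-methyl-1-(trimethylsilyl)hex-5-en-1-yn-3-ol | C=C(C)C[C@@H](O)C#C[Si](C)(C)C | intermediate
12 | (R)-5-methylhex-5-en-1-yn-3-ol | C=C(C)C[C@@H](O)C#C | intermediate
13 | (R)-triethyl(5-methylhex-5-en-1-yn-3-yloxy)silane | C=C(C)C[C@@H](O[Si](CC)(CC)CC)C#C | intermediate
14 | east allene, (R)-triethyl(6-methylhepta-1,2,6-trien-4-yloxy)silane | C=C(C)C[C@@H](O[Si](CC)(CC)CC)C=C=C | intermediate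
15 | nickelalactone (DBU ligands omitted), C8 cis to C13 | O=C1O[Ni]C/C1=C\[C@H](O[Si](CC)(CC)CC)CC(C)=C | intermediate
16 | syn γ-hydroxy α-methylene acid | C=C(C(=O)O)[C@@H]([C@@H](O)/C=C(/CO[Si](c1ccccc1)(c1ccccc1)C(C)(C)C)[C@@H]1O[C@@H]1C=C)[C@H](O[Si](CC)(CC)CC)CC(C)=C | intermediate
17 | cis-lactone with C8–OSiEt3 | C=C1C(=O)O[C@@H](/C=C(/CO[Si](c2ccccc2)(c2ccccc2)C(C)(C)C)[C@@H]2O[C@@H]2C=C)[C@H]1[C@H](O[Si](CC)(CC)CC)CC(C)=C | intermediate
18 | cis-lactone with free C8–OH | C=C1C(=O)O[C@@H](/C=C(/CO[Si](c2ccccc2)(c2ccccc2)C(C)(C)C)[C@@H]2O[C@@H]2C=C)[C@H]1[C@H](O)CC(C)=C | intermediate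
19 | C8 angelate | C=C1C(=O)O[C@@H](/C=C(/CO[Si](c2ccccc2)(c2ccccc2)C(C)(C)C)[C@@H]2O[C@@H]2C=C)[C@H]1[C@H](OC(=O)/C(C)=C\C)CC(C)=C | intermediate
20 | ten-membered (1(10)Z,4Z)-diene, cis-2,3-epoxide | C=C1C(=O)O[C@H]2/C=C(/CO[Si](c3ccccc3)(c3ccccc3)C(C)(C)C)[C@@H]3O[C@@H]3/C=C(/C)C[C@@H](OC(=O)/C(C)=C\C)[C@@H]12 | intermediate
21 | 1,10;2,3-diepoxide, O15 silyl ether | C=C1C(=O)O[C@H]2/C=C(/CO[Si](c3ccccc3)(c3ccccc3)C(C)(C)C)[C@@H]3O[C@@H]3[C@H]3O[C@@]3(C)C[C@@H](OC(=O)/C(C)=C\C)[C@@H]12 | intermediate
22 | CNP0157626.1 | C=C1C(=O)O[C@H]2/C=C(/CO)[C@@H]3O[C@@H]3[C@H]3O[C@@]3(C)C[C@@H](OC(=O)/C(C)=C\C)[C@@H]12 | target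

Total steps: 17. Longest linear sequence: 13 (steps 1–7 and 12–17).

Steps most likely to fail

1. Step 12.
- **What may go wrong:** Allyl transfer to the hindered (Z)-enal may be slow. DBU may isomerise the enal or open the epoxide. Loss of the allyl geometry would erode the cis C6/C7 relationship, and the facial bias from C8 may be weak.
- **Fallback:** it sets out from 14 and 9 and comes back at 17 through 16. Platinum-catalysed diboration of the terminal π bond of 14 (Pt(dba)2, PCy3, B2pin2, toluene, 50 °C) should give the (Z)-2,3-bis(pinacolboryl)alkene F1. Uncatalysed allylboration of 9 by F1 through a closed chair should give the syn alkenylboronate alcohol F2, which forms C6–C7 only. Copper-catalysed carboxylation of F2 with CO2 ((IPr)CuCl, KOt-Bu, THF, 70 °C) should then form C11–C12 and give 16, which closes to 17.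

2. Step 15.
- **What may go wrong:** Closure onto the 1,1-disubstituted alkene may be slow. The carbene may engage the lactone methylene instead, giving an eight-membered ring. Oligomerisation may compete, and the cis-dialkenyl epoxide may undergo Cope rearrangement at the reaction temperature.
- **Fallback:** it sets out from 19 and comes back at 21. Conjugate addition of thiophenol (PhSH, cat. Et3N, CH2Cl2, 0 °C) masks C11=C13 as the sulfide F3 (C11 epimers). Metathesis of F3 should give the macrocyclic sulfide F4. mCPBA (2 equiv) oxidises sulfur and epoxidises C1=C10 to give the sulfoxide diepoxide F5. Thermal syn-elimination (toluene, CaCO3, 90 °C) then restores the methylene group and gives 21.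

3. Step 16.
- **What may go wrong:** Facial selectivity will be poor if the ring adopts a conformer that exposes the other face of C1=C10. Competing oxidation of C4=C5 is also possible.
- **Fallback:** it sets out from 20 and comes back at 21. NBS in aqueous acetone forms the bromonium ion on the accessible face. Water opens it at the tertiary C10 from the opposite face to give the bromohydrin F6. Closure with Ag2O displaces bromide at C1 with inversion, so oxygen ends on the face that the peracid did not reach.

Further compounds
F1 | step 12 | (Z)-2,3-bis(pinacolboryl)alkene from allene 14 | CC1(C)OB(C/C(B2OC(C)(C)C(C)(C)O2)=C\[C@H](O[Si](CC)(CC)CC)CC(C)=C)OC1(C)C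
F2 | step 12 | syn alkenylboronate alcohol | C=C(B1OC(C)(C)C(C)(C)O1)[C@@H]([C@@H](O)/C=C(/CO[Si](c1ccccc1)(c1ccccc1)C(C)(C)C)[C@@H]1O[C@@H]1C=C)[C@H](O[Si](CC)(CC)CC)CC(C)=C
F3 | step 15 | thiophenol adduct of 19 (C11 epimers) | c1ccccc1SCC1C(=O)O[C@@H](/C=C(/CO[Si](c2ccccc2)(c2ccccc2)C(C)(C)C)[C@@H]2O[C@@H]2C=C)[C@H]1[C@H](OC(=O)/C(C)=C\C)CC(C)=C
F4 | step 15 | macrocyclic sulfide | c1ccccc1SCC1C(=O)O[C@H]2/C=C(/CO[Si](c3ccccc3)(c3ccccc3)C(C)(C)C)[C@@H]3O[C@@H]3/C=C(/C)C[C@@H](OC(=O)/C(C)=C\C)[C@@H]12
F5 | step 15 | sulfoxide diepoxide | c1ccccc1S(=O)CC1C(=O)O[C@H]2/C=C(/CO[Si](c3ccccc3)(c3ccccc3)C(C)(C)C)[C@@H]3O[C@@H]3[C@H]3O[C@@]3(C)C[C@@H](OC(=O)/C(C)=C\C)[C@@H]12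
F6 | step 16 | C1-bromo C10-hydroxy bromohydrin | C=C1C(=O)O[C@H]2/C=C(/CO[Si](c3ccccc3)(c3ccccc3)C(C)(C)C)[C@@H]3O[C@@H]3[C@H](Br)[C@@](C)(O)C[C@@H](OC(=O)/C(C)=C\C)[C@@H]12
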